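The clock stops at 40 h in amber, red, grey and green, and these flasks differ in their loading of catalyst.

| flask | substrate | reagent | catalyst | remark | time |
|---|---|---|---|---|---|
| elm | 1 M | 1.5 equiv | 0.14 mol% | run made earlier |  |
| larch | 1 M | 1.5 equiv | 1.2 mol% | run made earlier |  |
| amber | 1.0 M | 1.50 equiv | 0.12 mol% |  | 40 h |
| red | 1.0 M | 1.50 equiv | 0.25 mol% |  | 40 h |
| grey | 1.0 M | 1.50 equiv | 0.5 mol% |  | 40 h |
| green | 1.0 M | 1.50 equiv | 1 mol% |  | 40 h |

| run | time / h | intermediate / % | target / % |
|---|---|---|---|
| elm | 5.00 | 8.6 | 0.2 |
| elm | 10.0 | 15.0 | 0.8 |
| elm | 15.0 | 18.7 | 0 |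
| elm | 20.0 | 22.9 | 1.0 |
| elm | 25.0 | 24.9 | 1.6 |
| elm | 30.0 | 26.2 | 1.2 |
| larch | 5.00 | 47.5 | 3.6 |
| larch | 10.0 | 57.7 | 9.6 |
| larch | 15.0 | 53.5 | 15.9 |
| larch | 20.0 | 45.6 | 21.3 |
| larch | 25.0 | 36.6 | 25.1 |
| larch | 30.0 | 28.7 | 28.8 |

(standard deviation of a reading: 0.5 percentage points)

* amount of intermediate at the end, in percent of the substrate charged for amber, red, grey, green, in this order
* the course of these numbers from the first flask to the last (falls all the way / falls, then rises / rises all the way / rises, then falls / hardly changes)

- "hardly changes" means that all values lie within two and a half points (for a concentration: within two and a half percent of the largest)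

Ida holds that catalyst makes intermediate, so more catalyst means more of it at the stop: after 5.00 h, larch shows 47.5% against 8.6% in elm. Ben answers with the balance of substrate, the limiting reagent: [substrate] + [intermediate] + [target] + whatever is unseen equals the charge. In larch, [intermediate] + [target] falls from 69.4% at 15.0 h to 57.5% at 30.0 h. Substrate can feed that sum but not drain it, so something unseen is taking intermediate.

Ben's reckoning is mine too. The first reading of elm gives a pseudo-first-order formation constant f of 0.0184 /h. Scaled with loading, f is 0.158 /h in larch, so substrate feeds in 8.48% of the charge between those two readings. The area under the intermediate curve of larch over those hours is 6.17 h in units of the charge. Dividing by it, the gain of target gives 0.0209 /h and the fall of the sum plus the feed gives a leak of 0.0331 /h.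

Ben takes the leak as free of catalyst and scales the target step with loading, so the loss constant g of elm is 0.0355 /h. That gives 24.9% at 30.0 h, against the reading of 26.2%.

Amber then has f = 0.0158 /h and g = 0.0352 /h, and 41.3 h is its peak hour, the time ln(f/g)/(f − g) at which a flask makes intermediate as fast as it uses it up. For larch the same formula gives 10.3 h, and its highest reading stands at 10.0 h.

By this reckoning amber stops just short of its peak, with f below g. The same reckoning puts the peak of green at 11.8 h, well before the stop. The consecutive first-order formula gives me 23.4% for amber and 20.7% for green, and for red 32.3%, higher than either.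

The forecast sides with Ben, a little above my figure for amber: 25.6%, 34.8%, 33.5%, 21.4%, rises, then falls, with the words “At low loading it has barely formed; at high loading it has already decayed.”

The flasks give 24.5%, 33.3%, 32.4%, 21.4%: rises, then falls.

    substrate + catalyst → catalyst + intermediate (k = 13.6 /M/h)
    reagent + catalyst + intermediate → catalyst + target (k = 1.34 /M²/h)
    intermediate → side product (k = 0.0314 /h)

Ida's view keeps the loadings below 0.34 mol%, where the row turns. Amber at 40.0 h still makes intermediate 1.03 times faster than it uses it up, each step taken net, and its reckoned peak hour is 41.3 h. The reckoned peak hour of red is 28.5 h, and red holds 33.6% of intermediate after 20.0 h and 33.3% after 40.0 h.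

(The runs were generated by integration from invented constants; the scatter is artificial.)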